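**Retrosynthetic overview**
- Cut the CH2 bridge at the aryl carbon: intermolecular Michael addition of a prenylated phloroacetophenone to a 6-methylidene triketone, released from the Mannich base of the chiral acyl-triketone (fragment union, last step).
- Aromatic half: one C-prenylation of phloroacetophenone; the aromatic ring (ring B) is bought, not built.
- Chiral ring (ring A): Dieckmann (intramolecular Claisen) closure of an acyclic triacylmethane ester, itself made by two C-acetylations of the methyl ketone of an α-methyl-α-prenyl acetoacetate.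
- Quaternary stereocentre: double Fráter–Seebach alkylation (MeI first, prenyl bromide second) of ethyl (S)-3-hydroxybutanoate, then oxidation of the carbinol.
- Ring order: ring A is the only ring formed (step 7); ring B comes intact from phloroacetophenone.

Assumption: β-triketones are written in the enol tautomer of the target SMILES, and enolates, alkoxides and phenoxides formed by the bases are taken as ionised forms of the numbered compounds, without numbers of their own.

**Route**

Step 1
Reactants: 1 1-(2,4,6-trihydroxyphenyl)ethan-1-one (phloroacetophenone); 2 1-bromo-3-methylbut-2-ene (prenyl bromide)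
Product: 3 1-[2,4,6-trihydroxy-3-(3-methylbut-2-en-1-yl)phenyl]ethan-1-one
Conditions: 1 (2 equiv), 10% aq. KOH, 0 °C; 2 (1 equiv) dropwise, 0 °C → rt; 1 M HCl; chromatography (excess 1 recovered)
Reagents that add atoms: none
Why: Phenoxide C-alkylation (SN2 C-prenylation) of the phloroglucinol anion is favoured over O-alkylation in water, the two free ring positions of 1 are equivalent, and the excess of 1 holds the reaction at the mono-prenyl stage.

Step 2
Reactants: 4 ethyl (3S)-3-hydroxybutanoate
Product: 5 ethyl (2S,3S)-3-hydroxy-2-methylbutanoate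
Conditions: LiN(i-Pr)2 (2.2 equiv, commercial solution), THF, −50 → −20 °C; MeI (1.3 equiv), DMPU, −50 → 0 °C; 1 M HCl
Reagents that add atoms: iodomethane (MeI), CI
Why: In this Fráter–Seebach alkylation the dilithium alkoxide–enolate is a rigid six-membered chelate whose C3 methyl shields one face, so MeI enters anti to it and sets C2 as S (anti product, high dr expected).

Step 3
Reactants: 5 ethyl (2S,3S)-3-hydroxy-2-methylbutanoate; 2 1-bromo-3-methylbut-2-ene
Product: 6 ethyl (2S,3S)-3-hydroxy-2-methyl-2-(3-methylbut-2-en-1-yl)butanoate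
Conditions: LiN(i-Pr)2 (2.3 equiv, commercial solution), THF, −78 → −15 °C; 2 (1.5 equiv), DMPU, −78 → 0 °C; 1 M HCl; chromatography to remove the minor C2 epimer
Reagents that add atoms: none
Why: In this second Fráter–Seebach alkylation the chelated tetrasubstituted enolate is again attacked anti to the C3 methyl by the reactive allylic bromide, so introducing methyl first and prenyl second sets the quaternary centre as 2S.

Step 4
Reactants: 6 ethyl (2S,3S)-3-hydroxy-2-methyl-2-(3-methylbut-2-en-1-yl)butanoate
Product: 7 ethyl (2S)-2-methyl-2-(3-methylbut-2-en-1-yl)-3-oxobutanoate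
Conditions: Dess–Martin periodinane (1.3 equiv), CH2Cl2, 0 °C → rt
Reagents that add atoms: none
Why: Dess–Martin oxidation of the secondary carbinol spares the trisubstituted alkene and removes the auxiliary C3 stereocentre, while the quaternary centre has no α-hydrogen and cannot epimerise, so the diastereomeric purity of 6 becomes the ee of 7.

Step 5
Reactants: 7 ethyl (2S)-2-methyl-2-(3-methylbut-2-en-1-yl)-3-oxobutanoate
Product: 8 ethyl (2S)-2-methyl-2-(3-methylbut-2-en-1-yl)-3,5-dioxohexanoate
Conditions: MgBr2·OEt2 (2.5 equiv), i-Pr2NEt (3 equiv), 1-acetylbenzotriazole (1.5 equiv), CH2Cl2, rt; 1 M HCl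
Reagents that add atoms: 1-acetylbenzotriazole, CC(=O)n1nnc2ccccc12
Why: This crossed Claisen-type C-acylation by soft enolisation is regiospecific because the acetyl CH3 is the only enolisable position of 7, the β-diketone is held as its magnesium chelate, and no alkoxide is present that could cleave the non-enolisable β-keto ester by retro-Claisen.

Step 6
Reactants: 8 ethyl (2S)-2-methyl-2-(3-methylbut-2-en-1-yl)-3,5-dioxohexanoate
Product: 9 ethyl (2S)-4-acetyl-2-methyl-2-(3-methylbut-2-en-1-yl)-3,5-dioxohexanoate
Conditions: AcCl (1.1 equiv), MgCl2 (1.1 equiv), pyridine (2.2 equiv), CH2Cl2, 0 °C → rt; cold 1 M HCl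
Reagents that add atoms: acetyl chloride, CC(=O)Cl
Why: Magnesium-chelate-directed C-acylation of the β-diketone (Rathke-type acylation) takes place at the central carbon and gives a triacylmethane whose two acetyl groups are equivalent, so either one can close the ring in the next step.

Step 7
Reactants: 9 ethyl (2S)-4-acetyl-2-methyl-2-(3-methylbut-2-en-1-yl)-3,5-dioxohexanoate
Product: 10 (4R)-2-acetyl-3,5-dihydroxy-4-methyl-4-(3-methylbut-2-en-1-yl)cyclohexa-2,5-dien-1-one
Conditions: LiN(i-Pr)2 (3.3 equiv, commercial solution), THF, −78 → 0 °C; 1 M HCl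
Reagents that add atoms: none
Why: In this Dieckmann (intramolecular Claisen) condensation the methine and then an acetyl CH3 are deprotonated, the methyl carbanion attacks the ethyl ester in a 6-exo-trig closure driven by loss of ethoxide and formation of the stabilised triketone enolate, and the untouched quaternary centre becomes 4R only through CIP re-ranking.

Step 8
Reactants: 10 (4R)-2-acetyl-3,5-dihydroxy-4-methyl-4-(3-methylbut-2-en-1-yl)cyclohexa-2,5-dien-1-one
Product: 11 (4R)-2-acetyl-6-[(dimethylamino)methyl]-3,5-dihydroxy-4-methyl-4-(3-methylbut-2-en-1-yl)cyclohexa-2,5-dien-1-one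
Conditions: Eschenmoser's salt (1.2 equiv), Et3N (1.0 equiv), CH2Cl2, 0 °C → rt
Reagents that add atoms: N,N-dimethylmethyleneiminium iodide (Eschenmoser's salt), C=[N+](C)C.[I-]
Why: In this Mannich reaction the preformed iminium ion is attacked by C6, the only free enol carbon of the triketone, and since no free formaldehyde is present a methylene-bridged homodimer of 10 is not expected.

Step 9
Reactants: 11 (4R)-2-acetyl-6-[(dimethylamino)methyl]-3,5-dihydroxy-4-methyl-4-(3-methylbut-2-en-1-yl)cyclohexa-2,5-dien-1-one; 3 1-[2,4,6-trihydroxy-3-(3-methylbut-2-en-1-yl)phenyl]ethan-1-one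
Product: 13 (4R)-2-acetyl-6-{[3-acetyl-2,4,6-trihydroxy-5-(3-methylbut-2-en-1-yl)phenyl]methyl}-3,5-dihydroxy-4-methyl-4-(3-methylbut-2-en-1-yl)cyclohexa-2,5-dien-1-one, via 6-methylidene trione 12 (not isolated)
Conditions: 3 (1.2 equiv), 1,4-dioxane, 80 °C, argon sweep (removes Me2NH), 3 h; dilute HCl wash; chromatography
Reagents that add atoms: none
Why: Thermal E1cB (retro-Mannich-type) loss of Me2NH gives the 2-methylidene-1,3-dione 12, a doubly activated acceptor, to which the single free ring carbon of phloroglucinol 3 adds in an intermolecular Michael addition followed by re-aromatisation, forming the CH2 bridge without touching the quaternary stereocentre.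

**Compound list**

1 | 1-(2,4,6-trihydroxyphenyl)ethan-1-one | CC(=O)c1c(O)cc(O)cc1O | starting material
2 | 1-bromo-3-methylbut-2-ene | CC(C)=CCBr | starting material
3 | 1-[2,4,6-trihydroxy-3-(3-methylbut-2-en-1-yl)phenyl]ethan-1-one | CC(=O)c1c(O)cc(O)c(CC=C(C)C)c1O | intermediate
4 | ethyl (3S)-3-hydroxybutanoate | C[C@H](O)CC(=O)OCC | starting material
5 | ethyl (2S,3S)-3-hydroxy-2-methylbutanoate | C[C@H](O)[C@H](C)C(=O)OCC | intermediate
6 | ethyl (2S,3S)-3-hydroxy-2-methyl-2-(3-methylbut-2-en-1-yl)butanoate | C[C@H](O)[C@](C)(CC=C(C)C)C(=O)OCC | intermediate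
7 | ethyl (2S)-2-methyl-2-(3-methylbut-2-en-1-yl)-3-oxobutanoate | CC(=O)[C@](C)(CC=C(C)C)C(=O)OCC | intermediate
8 | ethyl (2S)-2-methyl-2-(3-methylbut-2-en-1-yl)-3,5-dioxohexanoate | CC(=O)CC(=O)[C@](C)(CC=C(C)C)C(=O)OCC | intermediate
9 | ethyl (2S)-4-acetyl-2-methyl-2-(3-methylbut-2-en-1-yl)-3,5-dioxohexanoate | CC(=O)C(C(C)=O)C(=O)[C@](C)(CC=C(C)C)C(=O)OCC | intermediate
10 | (4R)-2-acetyl-3,5-dihydroxy-4-methyl-4-(3-methylbut-2-en-1-yl)cyclohexa-2,5-dien-1-one | CC(=O)C1=C(O)[C@](C)(CC=C(C)C)C(O)=CC1=O | intermediate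
11 | (4R)-2-acetyl-6-[(dimethylamino)methyl]-3,5-dihydroxy-4-methyl-4-(3-methylbut-2-en-1-yl)cyclohexa-2,5-dien-1-one | CC(=O)C1=C(O)[C@](C)(CC=C(C)C)C(O)=C(CN(C)C)C1=O | intermediate
12 | (4S)-2-acetyl-3-hydroxy-4-methyl-4-(3-methylbut-2-en-1-yl)-6-methylidenecyclohex-2-ene-1,5-dione (same spatial arrangement as 10; descriptor changes by CIP ranking only) | CC(=O)C1=C(O)[C@](C)(CC=C(C)C)C(=O)C(=C)C1=O | intermediate
13 | (4R)-2-acetyl-6-{[3-acetyl-2,4,6-trihydroxy-5-(3-methylbut-2-en-1-yl)phenyl]methyl}-3,5-dihydroxy-4-methyl-4-(3-methylbut-2-en-1-yl)cyclohexa-2,5-dien-1-one | CC(=O)C1=C(O)[C@](C)(CC=C(C)C)C(O)=C(Cc2c(O)c(CC=C(C)C)c(O)c(C(C)=O)c2O)C1=O | target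

**Summary**

Total step count: 9. Longest linear sequence: 8 steps (4 → 13, steps 2 to 9); step 1 supplies the aromatic partner 3.

The three steps most likely to fail:

Step 3 (crowded quaternary alkylation; yield and dr). The fallback sets out from 5 and comes back at 6. The dianion of 5 is alkylated with the smaller allyl bromide (LiN(i-Pr)2, THF/DMPU), which gives ethyl (2S,3S)-3-hydroxy-2-methyl-2-(prop-2-en-1-yl)butanoate F1 with the same anti sense. The prenyl group is then completed by olefin cross-metathesis of F1 with excess 2-methylbut-2-ene (second-generation Grubbs catalyst RuCl2(=CHPh)(PCy3)(H2IMes), CH2Cl2, 40 °C), which delivers 6.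

Step 7 (Dieckmann closure of the triacylmethane onto an ester next to the quaternary carbon). The fallback sets out from 3 and comes back at 10, so it replaces the whole acyclic sequence. Compound 3 is C-methylated with dearomatisation at the prenyl-bearing carbon (MeI, NaOMe, MeOH, 0 °C → rt) to give racemic 2-acetyl-3,5-dihydroxy-4-methyl-4-(3-methylbut-2-en-1-yl)cyclohexa-2,5-dien-1-one F2. Preparative HPLC on a chiral stationary phase (amylose tris(3,5-dimethylphenylcarbamate), hexane/i-PrOH with 0.1% TFA) then separates 10 from (4S)-2-acetyl-3,5-dihydroxy-4-methyl-4-(3-methylbut-2-en-1-yl)cyclohexa-2,5-dien-1-one F3, which is discarded.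

Step 9 (fragment union; risk of CH2 scrambling to symmetrical dimers or of sluggish elimination). The fallback sets out from 3 and 10 and comes back at 13, with the roles of the partners reversed. Compound 3 is aminomethylated at its free ring carbon with Eschenmoser's salt (CH2Cl2, Et3N, rt) to give 1-{3-[(dimethylamino)methyl]-2,4,6-trihydroxy-5-(3-methylbut-2-en-1-yl)phenyl}ethan-1-one F4. Heating F4 with 10 (1,4-dioxane, 80–100 °C) releases the ortho-quinone methide 2-acetyl-3,5-dihydroxy-6-methylidene-4-(3-methylbut-2-en-1-yl)cyclohexa-2,4-dien-1-one F5, which is trapped by the enol carbon C6 of 10 in a Michael addition to give 13.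

**Further compounds**

F1 | step 3 | ethyl (2S,3S)-3-hydroxy-2-methyl-2-(prop-2-en-1-yl)butanoate | C[C@H](O)[C@](C)(CC=C)C(=O)OCC
F2 | step 7 | racemic 2-acetyl-3,5-dihydroxy-4-methyl-4-(3-methylbut-2-en-1-yl)cyclohexa-2,5-dien-1-one | CC(=O)C1=C(O)C(C)(CC=C(C)C)C(O)=CC1=O
F3 | step 7 | (4S)-2-acetyl-3,5-dihydroxy-4-methyl-4-(3-methylbut-2-en-1-yl)cyclohexa-2,5-dien-1-one | CC(=O)C1=C(O)[C@@](C)(CC=C(C)C)C(O)=CC1=O
F4 | step 9 | 1-{3-[(dimethylamino)methyl]-2,4,6-trihydroxy-5-(3-methylbut-2-en-1-yl)phenyl}ethan-1-one | CC(=O)c1c(O)c(CN(C)C)c(O)c(CC=C(C)C)c1O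
F5 | step 9 | 2-acetyl-3,5-dihydroxy-6-methylidene-4-(3-methylbut-2-en-1-yl)cyclohexa-2,4-dien-1-one | CC(=O)C1=C(O)C(CC=C(C)C)=C(O)C(=C)C1=O
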